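**Assumptions.** The target has no stereocentres, so there is no enantiomer to control. The only stereo-element in the route is the E-chalcone alkene, which is lost on ring closure. Compound 1 is taken as commercially available; it can also be made from xanthoxylin by BCl3 mono-demethylation.

## Retrosynthesis
1. Pollenitin 8-acetate comes from the 3,4'-di-O-benzyl 8-acetate by hydrogenolysis. The 8-acetate comes from the 5,8-dihydroxy compound by chemoselective acetylation of the non-chelated 8-OH.
2. Key disconnection: the C8–O bond. It is formed last by an Elbs persulfate C–H hydroxylation, para to the chelated 5-OH, on a simple 5-hydroxy-7-methoxyflavonol. This avoids carrying a labile, hydroquinone-prone tetraoxygenated A-ring through the route.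
3. The 3,4'-di-O-benzyl-5-hydroxy-7-methoxyflavonol comes from a 3-OH flavonol by benzylation. That flavonol comes from a 2'-hydroxychalcone by oxidative cyclisation (C ring).
4. The chalcone comes from commercial 2',6'-dihydroxy-4'-methoxyacetophenone (A ring) and 4-benzyloxybenzaldehyde (B ring).
5. Ring order: A and B rings are commercial. The C ring is formed in step 2. The C8 oxygen is installed in step 4.

## Forward route

**Step 1**
Reactants: 1 (2',6'-dihydroxy-4'-methoxyacetophenone); 2 (4-benzyloxybenzaldehyde)
Product: 3, (E)-3-(4-benzyloxyphenyl)-1-(2,6-dihydroxy-4-methoxyphenyl)prop-2-en-1-one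
Conditions: 50% aq KOH, EtOH, rt, 48 h; then 2 M HCl
Reagents that add atoms: none
Why: Claisen–Schmidt condensation; excess base is needed because both phenols are deprotonated, and the E-enone is the thermodynamic product.

**Step 2**
Reactants: 3; hydrogen peroxide
Product: 4, 4'-benzyloxy-3,5-dihydroxy-7-methoxyflavone
Conditions: 30% H2O2, 2 M NaOH, EtOH, 0 °C to rt, 16 h; then HCl
Reagents that add atoms: hydrogen peroxide, OO
Why: Algar–Flynn–Oyamada oxidative cyclisation. Weitz–Scheffer epoxidation is followed by 2'-phenolate ring closure to the dihydroflavonol, which is oxidised to the flavonol. The 5-OH is H-bonded to C4=O and survives. No new stereocentre remains because C2/C3 become sp2.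

**Step 3**
Reactants: 4; benzyl bromide
Product: 5, 3,4'-bis(benzyloxy)-5-hydroxy-7-methoxyflavone
Conditions: BnBr (1.2 equiv), K2CO3, DMF, rt, 12 h
Reagents that add atoms: benzyl bromide, BrCc1ccccc1
Why: Williamson etherification at the most acidic, non-chelated 3-OH, while the chelated 5-OH is untouched. This also removes the oxidation-prone flavonol enol before the Elbs step.

**Step 4 (key step)**
Reactants: 5; potassium persulfate
Product: 6, 3,4'-bis(benzyloxy)-5,8-dihydroxy-7-methoxyflavone
Conditions: K2S2O8 (1.3 equiv), aq NaOH, pyridine, 0 °C to rt, 24 h; then 2 M HCl, EtOH, 60 °C, N2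
Reagents that add atoms: potassium persulfate, [K+].[K+].[O-]S(=O)(=O)OOS(=O)(=O)[O-] (contributes the C8–O oxygen; sulfate is lost on hydrolysis)
Why: Elbs persulfate oxidation. The 5-phenolate attacks the peroxide O–O through its para carbon, C8, giving the 8-aryl sulfate; acid hydrolysis releases the 8-OH. This extends known Elbs 8-hydroxylation of 5-hydroxyflavones. Ortho attack at C6 should be the minor pathway.

**Step 5**
Reactants: 6; acetic anhydride
Product: 7, 8-acetoxy-3,4'-bis(benzyloxy)-5-hydroxy-7-methoxyflavone
Conditions: Ac2O (1.2 equiv), pyridine, CH2Cl2, 0 °C to rt, 2 h (no DMAP)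
Reagents that add atoms: acetic anhydride, CC(=O)OC(C)=O
Why: Chemoselective O-acylation. The free 8-OH reacts, while the 5-OH is locked in a hydrogen bond to C4=O. Running this immediately after step 4 also limits air oxidation of the 5,8-hydroquinone.

**Step 6**
Reactants: 7
Product: 8, pollenitin 8-acetate (target)
Conditions: H2 (1 atm), 10% Pd/C, THF/EtOAc 1:1, rt, 3 h
Reagents that add atoms: none
Why: Hydrogenolysis of the 3-O- and 4'-O-benzyl ethers. The aryl acetate, 7-OMe, chelated 5-OH and C2=C3 enone survive; aprotic solvents avoid acetate methanolysis.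

## Compound list
1 | 2',6'-dihydroxy-4'-methoxyacetophenone | CC(=O)c1c(O)cc(OC)cc1O | starting material
2 | 4-benzyloxybenzaldehyde | O=Cc1ccc(OCc2ccccc2)cc1 | starting material
3 | (E)-4-benzyloxy-2',6'-dihydroxy-4'-methoxychalcone | COc1cc(O)c(C(=O)/C=C/c2ccc(OCc3ccccc3)cc2)c(O)c1 | intermediate
4 | 4'-benzyloxy-3,5-dihydroxy-7-methoxyflavone | COc1cc(O)c2c(=O)c(O)c(-c3ccc(OCc4ccccc4)cc3)oc2c1 | intermediate
5 | 3,4'-bis(benzyloxy)-5-hydroxy-7-methoxyflavone | COc1cc(O)c2c(=O)c(OCc3ccccc3)c(-c3ccc(OCc4ccccc4)cc3)oc2c1 | intermediate
6 | 3,4'-bis(benzyloxy)-5,8-dihydroxy-7-methoxyflavone | COc1cc(O)c2c(=O)c(OCc3ccccc3)c(-c3ccc(OCc4ccccc4)cc3)oc2c1O | intermediate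
7 | 8-acetoxy-3,4'-bis(benzyloxy)-5-hydroxy-7-methoxyflavone | COc1cc(O)c2c(=O)c(OCc3ccccc3)c(-c3ccc(OCc4ccccc4)cc3)oc2c1OC(C)=O | intermediate
8 | pollenitin 8-acetate | COc1cc(O)c2c(=O)c(O)c(-c3ccc(O)cc3)oc2c1OC(C)=O | target

**Total steps: 6. Longest linear sequence: 6.**

## Three steps most likely to fail
1. **Step 4 (Elbs C8 hydroxylation).** Risks are low yield, C6 versus C8 selectivity, and over-oxidation of the 5,8-hydroquinone to the quinone.
   Fallback: oxidise 5 with Fremy's salt (Teuber reaction) to the 5,8-quinone, reduce it with Na2S2O4 to 6, and continue from step 5. This is a radical para-oxygenation, a different mechanism from persulfate attack.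
2. **Step 2 (AFO on the 2',6'-dihydroxychalcone).** Aurone formation or oxidative decomposition of the electron-rich A ring may compete.
   Fallback: cyclise 3 to the flavanone (NaOAc, EtOH, reflux), nitrosate at C3 (isoamyl nitrite, HCl), then hydrolyse and tautomerise to flavonol 4. This avoids peroxide and strong base.
3. **Step 6 (final hydrogenolysis).** Risks are saturation of C2=C3, loss or migration of the 8-acetate, and catalyst poisoning.
   Fallback: remove the benzyl groups with BCl3 and pentamethylbenzene in CH2Cl2 at −78 °C. This is a Lewis-acid cleavage, and the 7-OMe and acetate should survive at that temperature.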